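## The problem

The target is a linear tridepside made of three orsellinate-type benzene rings. The C4 oxygen of ring A (the methyl benzoate ring) is acylated by the carboxyl of ring B, and the C4 oxygen of ring B by the carboxyl of ring C. There is no stereocentre, so nothing has to be controlled in space. The difficulty is telling apart six oxygen functions on three almost identical 2,4-dioxygenated 6-methylbenzoyl units. Ring A needs its chelated C2 oxygen methylated and its C4 oxygen acylated, which is the reverse of the innate reactivity of an orsellinate; ring B needs C2–OH free and C4–O acylated; ring C needs C2–OH free and C4–OMe. The two depside links are aryl esters. They are shielded by two ortho substituents but are still cleaved or shifted by alkoxide, hydroxide and amines, so no saponification or basic deprotection can come late, and the free ortho hydroxyls must be uncovered under neutral conditions at the end. Every acyl partner is a 2,6-disubstituted benzoic acid, so each esterification needs a strongly activated acyl donor. The key step rests on ring A: CH3 at C6, CO2Me at C1 and OMe at C2 sit on three adjacent carbons, with the C4 oxygen meta to both flanking groups. This is the pattern left when an aryne beside a methoxy group takes a carbon nucleophile at the remote carbon and a carbon electrophile at the carbon next to oxygen.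

## Retrosynthesis

Target 23 is first traced to dibenzyl ether 22 by cutting the two benzyl–oxygen bonds that mask the ortho hydroxyls of rings B and C. Benzyl is preferred to silyl, acetal or acyl masks because hydrogen over Pd/C is neutral and leaves both aryl esters alone. The skeleton of 22 is no simpler, but it has no free phenol, so the ester-forming steps before it need no selectivity. The forward step must remove two hindered benzyl ethers without touching aryl–oxygen bonds.

Cutting the acyl–oxygen bond between rings A and B divides 22 into phenol 10 and acid 20, which is used as its chloride 21. This link is cut before the B–C link because 10 has one hydroxyl and 20 has none, so the union is unambiguous and the halves are of similar size. Cutting B–C first would leave an A–B ester whose two ring B hydroxyls still have to be distinguished. The forward reaction asks a 2,6-disubstituted benzoyl chloride to acylate a moderately nucleophilic phenol in the presence of an existing depside ester.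

Phenol 10 comes from silyl ether 9 by cleavage of the O–Si bond. In 9 the C6–CH3 and C1–CO2Me bonds are cut together, which leads back through arylmagnesium 8 and aryne 7 to aryllithium 6, and so to chloroarene 3, methylmagnesium bromide 4 and methyl chloroformate 5. The neighbouring option is to take ring A from an orsellinate, which means methylating the hydrogen-bonded C2 hydroxyl while the more reactive C4 hydroxyl stays free, a protect–methylate–deprotect sequence. The aryne cut instead starts from a 1,3,5-trisubstituted benzene with no carbon substituents and sets methyl, ester and ortho-methoxy in one flask, with the C4 oxygen already differentiated as a silyl ether. The forward reaction needs deprotonation only between Cl and OMe and addition of methyl only at the carbon remote from OMe.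

Silyl ether 3 is cut at its O–Si bond to 3-chloro-5-methoxyphenol 1 and chlorotriisopropylsilane 2. Triisopropylsilyl is chosen over methoxymethyl, carbamate or smaller silyl groups because those direct or permit ortho-metalation, whereas the bulky silyl ether neither coordinates lithium nor leaves room beside itself. The forward reaction is a routine silylation.

Acid 20 is traced to aldehyde 19 by a change of oxidation state, 19 to phenol 18 by cutting a benzyl–oxygen bond, and 18 to acid 16 (as chloride 17) and dihydroxy aldehyde 11 by cutting the B–C acyl–oxygen bond. Carrying the ring B carboxyl as a formyl group is preferred to an ester, because an ester would need a protecting group removable beside benzyl ethers and an aryl ester. The aldehyde is bought, holds the ortho hydroxyl in a hydrogen bond so that acylation goes to the para hydroxyl, and is oxidized by chlorite at about pH 4. The forward sequence needs site-selective mono-acylation of 11, alkylation of the chelated hydroxyl without disturbing the new ester, and a mild aldehyde oxidation.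

Acid 16 is reduced to the same building block: oxidation state change to aldehyde 15, benzyl–oxygen cut to 13 with benzyl bromide 14, methyl–oxygen cut to 11 with iodomethane 12. Using 11 for both rings B and C keeps the number of starting materials small. It also replaces the hydrolysis of a doubly ortho-substituted benzoate, which an ester-based route would need, by a chlorite oxidation. The forward steps rely on the 4-hydroxyl of 11 alkylating before the chelated 2-hydroxyl.

## Roads not taken

Alternative 1: Ring C is dismantled completely and rebuilt last by a Danheiser benzannulation. The substrate is diazoketone A1, methyl 4-({2-(benzyloxy)-4-{[(2E)-5-diazo-3-methyl-4-oxopent-2-enoyl]oxy}-6-methylbenzoyl}oxy)-2-methoxy-6-methylbenzoate. Irradiated with methoxyacetylene A2, it would undergo Wolff rearrangement with 1,2-alkenyl shift to a vinylketene, (2+2) addition of the alkyne, four-electron opening of the cyclobutenone and six-electron closure, giving phenol A3, the target with only the ring B hydroxyl benzylated.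
- Merits: four ring bonds form in one operation. The regiochemistry is built in, since the phenol oxygen comes from the ketene carbonyl and the methoxy group from the alkyne, so ring C needs neither a protecting group nor a selective O-methylation. In this respect it is better than the chosen plan.
- Weak points: A1 combines a diazo group with an electron-poor enoate, which invites dipolar cycloaddition. Its enoyl aryl ester is a reactive acyl donor. Ultraviolet light on a molecule with two aryl esters risks photo-Fries rearrangement. A2 is volatile and unstable.
- Comparison: the route builds the ring that is easiest to obtain (ring C is two alkylations and an oxidation from 11) and leaves ring A and the differentiation of ring B to classical means. The chosen plan spends its skeletal bond formation on ring A, where it removes protecting-group steps, and runs its risky step on a simple early intermediate rather than on a late didepside.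

Alternative 2: Ring A is cut at C1–C6 and C2–C3. The B–C acid chloride 21 would acylate 4-hydroxy-6-methyl-2H-pyran-2-one A4 to give pyranone ester A5, 6-methyl-2-oxo-2H-pyran-4-yl 2-(benzyloxy)-4-{[2-(benzyloxy)-4-methoxy-6-methylbenzoyl]oxy}-6-methylbenzoate. A5 would add methyl 3-methoxypropiolate A6 across C3 and C6, and decarboxylative cycloreversion of the bridged lactone would give A7, which is the same compound as 22.
- Merits: it is highly convergent, A4 is cheap, and the polarities match the required orientation (the nucleophilic pyranone C3 meets the methoxy-bearing alkyne carbon). The A–B ester is in place before ring A exists, so the separate phenol synthesis of steps 1 to 3 disappears. On convergence and step count it is at least as good as the chosen plan.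
- Weak points: 2-pyranones are sluggish dienes that usually need high temperature. A5 is a vinylogous mixed anhydride prone to acyl transfer and 1,3-acyl shift when heated. A6 is a push–pull alkyne of low dienophilicity and is not a shelf reagent.
- Comparison: the heat would be applied to the most advanced and most labile intermediate. The chosen plan sets against the shorter count a key step of a known reaction type, carried out at low temperature on silyl ether 3.

Alternative 3: Ring B is cut at its C1–C6 bond. The triketo ester A8, methyl 2-methoxy-6-methyl-4-[(3,5,7-trioxooctanoyl)oxy]benzoate, would enolize at chain C2, add to the C7 ketone and aromatize by two dehydrations to A9, methyl 4-[(2,4-dihydroxy-6-methylbenzoyl)oxy]-2-methoxy-6-methylbenzoate.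
- Merits: the fold is biomimetic, and ring B arrives with both hydroxyls free and already esterified to ring A. Acylation of the para hydroxyl of A9 with chloride 17 and one hydrogenolysis would finish the synthesis. This saves the benzylation of step 8, a real advantage over the chosen plan.
- Weak points: A8 must be made from a 3,5,7-trioxooctanoic acid that decarboxylates readily and is hard to esterify with a phenol. The aryl ester is a far better leaving group than the alkyl esters for which the aldol mode is known, so Claisen-type closure onto C1 and enol lactonization would both be favoured, and both expel the ring A phenoxide. Ring A still has to be made, as phenol 10, so the hardest substitution problem is untouched.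
- Comparison: against its one extra protecting-group step, the chosen plan forms each depside bond by a reaction that cannot eject a ring already attached.

Key step: step 2

Assumption: 2,4-dihydroxy-6-methylbenzaldehyde 11, not the corresponding acid, is taken as the purchasable source of rings B and C, because a formyl group is a carboxyl that needs no protecting group and is unveiled by chlorite near neutrality.

## Route

Step 1
Reactants: 1 3-chloro-5-methoxyphenol; 2 chlorotriisopropylsilane
Product: 3 (3-chloro-5-methoxyphenoxy)triisopropylsilane
Conditions: imidazole, DMF, rt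
Reagents that add atoms: none
Why: O-Silylation of a phenol with a silyl chloride and imidazole; the triisopropylsilyl ether withstands amide bases and Grignard reagents and screens both of its ortho positions from metalation.

Step 2
Reactants: 3 (3-chloro-5-methoxyphenoxy)triisopropylsilane; 4 methylmagnesium bromide; 5 methyl chloroformate
Product: 9 methyl 2-methoxy-6-methyl-4-[(triisopropylsilyl)oxy]benzoate, via aryllithium 6 (not isolated), via aryne 7 (not isolated), via arylmagnesium bromide 8 (not isolated)
Conditions: lithium 2,2,6,6-tetramethylpiperidide (1.2 equiv), THF, −78 °C; 4 (3–4 equiv), −78 °C → rt; then transfer into 5 (excess), THF, −78 °C → rt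
Reagents that add atoms: none
Why: The hindered amide base removes the ring proton between Cl and OMe, the most acidic site because it is flanked by two inductively withdrawing groups and the methoxy oxygen can hold lithium, giving aryllithium 6; the two positions beside the silyl ether are sterically screened and lack a coordinating oxygen. On warming, 6 loses LiCl to give aryne 7. Methyl from 4 adds to the aryne carbon remote from OMe, because the aryne is polarized so that this carbon is the electrophilic one and the developing carbanion then sits next to the withdrawing, chelating oxygen; the distant silyloxy group has only a minor influence. The resulting arylmagnesium bromide 8 is acylated by 5 at low temperature under inverse addition, and the ester formed, flanked by methyl and methoxy, resists a second addition. The closest known reaction type is aryne generation from an ortho-lithiated 3-haloanisole or 1,3-dihaloarene, carbomagnesiation by a Grignard reagent and capture of the new arylmagnesium by a carbonyl electrophile in one pot. No ring is closed and no stereocentre is formed; the step makes the C6–CH3 and C1–CO2Me bonds. The two selectivities needed, the site of deprotonation and the direction of addition, are both governed by the methoxy group; excess 4 and a non-nucleophilic amide keep methyl transfer ahead of addition of 8 or of the base to the aryne.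

Step 3
Reactants: 9 methyl 2-methoxy-6-methyl-4-[(triisopropylsilyl)oxy]benzoate
Product: 10 methyl 4-hydroxy-2-methoxy-6-methylbenzoate
Conditions: Bu4NF, AcOH, THF, 0 °C
Reagents that add atoms: none
Why: Fluoride cleavage of an aryl silyl ether; the acetic acid buffer protonates the phenoxide as it forms, and the doubly ortho-substituted methyl ester is inert to these conditions.

Step 4
Reactants: 11 2,4-dihydroxy-6-methylbenzaldehyde; 12 iodomethane
Product: 13 2-hydroxy-4-methoxy-6-methylbenzaldehyde
Conditions: K2CO3 (1 equiv), acetone, rt
Reagents that add atoms: none
Why: Williamson etherification; the 4-hydroxyl, para to formyl, is the more acidic and freely accessible one, whereas the 2-hydroxyl is tied up in a hydrogen bond to the carbonyl, so one equivalent of alkylating agent should go to O-4.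

Step 5
Reactants: 13 2-hydroxy-4-methoxy-6-methylbenzaldehyde; 14 benzyl bromide
Product: 15 2-(benzyloxy)-4-methoxy-6-methylbenzaldehyde
Conditions: K2CO3, DMF, 60 °C
Reagents that add atoms: none
Why: Williamson etherification of the remaining chelated phenol, which alkylates cleanly once a polar aprotic solvent and mild heating break the hydrogen bond.

Step 6
Reactants: 15 2-(benzyloxy)-4-methoxy-6-methylbenzaldehyde
Product: 16 2-(benzyloxy)-4-methoxy-6-methylbenzoic acid
Conditions: NaClO2, NaH2PO4, 2-methyl-2-butene, t-BuOH/THF/H2O, rt
Reagents that add atoms: sodium chlorite, [Na+].[O-]Cl=O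
Why: Pinnick oxidation; chlorous acid converts the hindered, electron-rich aldehyde into the acid at about pH 4, and excess alkene traps the hypochlorous acid that would otherwise chlorinate the activated ring.

Step 7
Reactants: 16 2-(benzyloxy)-4-methoxy-6-methylbenzoic acid; 11 2,4-dihydroxy-6-methylbenzaldehyde
Product: 18 4-formyl-3-hydroxy-5-methylphenyl 2-(benzyloxy)-4-methoxy-6-methylbenzoate, via acid chloride 17 (not isolated)
Conditions: (COCl)2, DMF (cat.), CH2Cl2, 0 °C → rt, evaporate; then 11 (1 equiv), Et3N, THF, 0 °C → rt
Reagents that add atoms: none
Why: Acid chloride formation followed by O-acylation of a phenol; triethylamine deprotonates the more acidic 4-hydroxyl of 11 while the 2-hydroxyl stays hydrogen-bonded to the formyl group, so one equivalent of the hindered chloride 17 should acylate the para oxygen only.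

Step 8
Reactants: 18 4-formyl-3-hydroxy-5-methylphenyl 2-(benzyloxy)-4-methoxy-6-methylbenzoate; 14 benzyl bromide
Product: 19 3-(benzyloxy)-4-formyl-5-methylphenyl 2-(benzyloxy)-4-methoxy-6-methylbenzoate
Conditions: K2CO3 (anhydrous), DMF, rt
Reagents that add atoms: none
Why: Williamson etherification of the chelated ring B hydroxyl; under anhydrous carbonate the only nucleophile present is the phenoxide being alkylated, and the neighbouring depside carbonyl is shielded by its two ortho substituents.

Step 9
Reactants: 19 3-(benzyloxy)-4-formyl-5-methylphenyl 2-(benzyloxy)-4-methoxy-6-methylbenzoate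
Product: 20 2-(benzyloxy)-4-{[2-(benzyloxy)-4-methoxy-6-methylbenzoyl]oxy}-6-methylbenzoic acid
Conditions: NaClO2, NaH2PO4, 2-methyl-2-butene, t-BuOH/THF/H2O, rt
Reagents that add atoms: sodium chlorite, [Na+].[O-]Cl=O
Why: Pinnick oxidation as in step 6; the weakly acidic aqueous medium leaves the aryl ester and both benzyl ethers untouched, which is why the ring B carboxyl was carried as a formyl group.

Step 10
Reactants: 20 2-(benzyloxy)-4-{[2-(benzyloxy)-4-methoxy-6-methylbenzoyl]oxy}-6-methylbenzoic acid; 10 methyl 4-hydroxy-2-methoxy-6-methylbenzoate
Product: 22 methyl 4-({2-(benzyloxy)-4-{[2-(benzyloxy)-4-methoxy-6-methylbenzoyl]oxy}-6-methylbenzoyl}oxy)-2-methoxy-6-methylbenzoate, via acid chloride 21 (not isolated)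
Conditions: (COCl)2, DMF (cat.), CH2Cl2, 0 °C → rt, evaporate; then 10, Et3N, 4-(dimethylamino)pyridine (cat.), CH2Cl2, 0 °C → rt
Reagents that add atoms: none
Why: Acid chloride formation and acyl-transfer-catalysed esterification of a phenol; 10 has a single hydroxyl and 21 has none, so no selectivity is required, and the existing B–C ester is protected from the phenoxide by its ortho substituents.

Step 11
Reactants: 22 methyl 4-({2-(benzyloxy)-4-{[2-(benzyloxy)-4-methoxy-6-methylbenzoyl]oxy}-6-methylbenzoyl}oxy)-2-methoxy-6-methylbenzoate
Product: 23 methyl 4-({2-hydroxy-4-[(2-hydroxy-4-methoxy-6-methylbenzoyl)oxy]-6-methylbenzoyl}oxy)-2-methoxy-6-methylbenzoate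
Conditions: H2 (1 atm), 10% Pd/C, EtOAc, rt
Reagents that add atoms: none
Why: Catalytic hydrogenolysis of two aryl benzyl ethers under neutral conditions; aryl esters, the methyl ester and the aryl methyl ethers are not reduced, so both depside links should survive the only deprotection of the endgame.

## Compound list

1 | 3-chloro-5-methoxyphenol | COc1cc(O)cc(Cl)c1 | starting material
2 | chlorotriisopropylsilane | CC(C)[Si](Cl)(C(C)C)C(C)C | starting material
3 | (3-chloro-5-methoxyphenoxy)triisopropylsilane | COc1cc(Cl)cc(O[Si](C(C)C)(C(C)C)C(C)C)c1 | intermediate
4 | methylmagnesium bromide | C[Mg]Br | starting material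
5 | methyl chloroformate | COC(=O)Cl | starting material
6 | [2-chloro-6-methoxy-4-(triisopropylsilyloxy)phenyl]lithium | COc1cc(O[Si](C(C)C)(C(C)C)C(C)C)cc(Cl)c1[Li] | intermediate
7 | 3-methoxy-5-(triisopropylsilyloxy)benzyne (1,2-didehydro-3-methoxy-5-(triisopropylsilyloxy)benzene) | COC1=CC(O[Si](C(C)C)(C(C)C)C(C)C)=CC#C1 | intermediate
8 | [2-methoxy-6-methyl-4-(triisopropylsilyloxy)phenyl]magnesium bromide | COc1cc(O[Si](C(C)C)(C(C)C)C(C)C)cc(C)c1[Mg]Br | intermediate
9 | methyl 2-methoxy-6-methyl-4-[(triisopropylsilyl)oxy]benzoate | COC(=O)c1c(C)cc(O[Si](C(C)C)(C(C)C)C(C)C)cc1OC | intermediate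
10 | methyl 4-hydroxy-2-methoxy-6-methylbenzoate | COC(=O)c1c(C)cc(O)cc1OC | intermediate
11 | 2,4-dihydroxy-6-methylbenzaldehyde | Cc1cc(O)cc(O)c1C=O | starting material
12 | iodomethane | CI | starting material
13 | 2-hydroxy-4-methoxy-6-methylbenzaldehyde | COc1cc(C)c(C=O)c(O)c1 | intermediate
14 | benzyl bromide | BrCc1ccccc1 | starting material
15 | 2-(benzyloxy)-4-methoxy-6-methylbenzaldehyde | COc1cc(C)c(C=O)c(OCc2ccccc2)c1 | intermediate
16 | 2-(benzyloxy)-4-methoxy-6-methylbenzoic acid | COc1cc(C)c(C(=O)O)c(OCc2ccccc2)c1 | intermediate
17 | 2-(benzyloxy)-4-methoxy-6-methylbenzoyl chloride | COc1cc(C)c(C(=O)Cl)c(OCc2ccccc2)c1 | intermediate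
18 | 4-formyl-3-hydroxy-5-methylphenyl 2-(benzyloxy)-4-methoxy-6-methylbenzoate | COc1cc(C)c(C(=O)Oc2cc(C)c(C=O)c(O)c2)c(OCc3ccccc3)c1 | intermediate
19 | 3-(benzyloxy)-4-formyl-5-methylphenyl 2-(benzyloxy)-4-methoxy-6-methylbenzoate | COc1cc(C)c(C(=O)Oc2cc(C)c(C=O)c(OCc3ccccc3)c2)c(OCc4ccccc4)c1 | intermediate
20 | 2-(benzyloxy)-4-{[2-(benzyloxy)-4-methoxy-6-methylbenzoyl]oxy}-6-methylbenzoic acid | COc1cc(C)c(C(=O)Oc2cc(C)c(C(=O)O)c(OCc3ccccc3)c2)c(OCc4ccccc4)c1 | intermediate
21 | 2-(benzyloxy)-4-{[2-(benzyloxy)-4-methoxy-6-methylbenzoyl]oxy}-6-methylbenzoyl chloride | COc1cc(C)c(C(=O)Oc2cc(C)c(C(=O)Cl)c(OCc3ccccc3)c2)c(OCc4ccccc4)c1 | intermediate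
22 | methyl 4-({2-(benzyloxy)-4-{[2-(benzyloxy)-4-methoxy-6-methylbenzoyl]oxy}-6-methylbenzoyl}oxy)-2-methoxy-6-methylbenzoate | COC(=O)c1c(C)cc(OC(=O)c2c(C)cc(OC(=O)c3c(C)cc(OC)cc3OCc4ccccc4)cc2OCc5ccccc5)cc1OC | intermediate
23 | methyl 4-({2-hydroxy-4-[(2-hydroxy-4-methoxy-6-methylbenzoyl)oxy]-6-methylbenzoyl}oxy)-2-methoxy-6-methylbenzoate | COC(=O)c1c(C)cc(OC(=O)c2c(C)cc(OC(=O)c3c(C)cc(OC)cc3O)cc2O)cc1OC | target

## Step count and least certain steps

Total step count: 11. Longest linear sequence: 8 steps (11 → 13 → 15 → 16 → 18 → 19 → 20 → 22 → 23, steps 4 to 11). The ring A branch (steps 1 to 3) joins at step 10.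

**Step 2 (key step).**
- What may go wrong: methyl transfer to the aryne may be too slow. The aryne would then be consumed by addition of the arylmagnesium already formed, or of the amide base, giving biaryl and aminated material. Some metalation beside the silyl ether would erode regiocontrol, and excess Grignard reagent could compete for the chloroformate.
- Fallback: it sets out from 3 and returns at 9. Aryllithium 6 is kept at −78 °C so that LiCl is not lost and is trapped there with 5 to give methyl 2-chloro-6-methoxy-4-[(triisopropylsilyl)oxy]benzoate F1. The chloride of F1 is then replaced by methyl in a Suzuki–Miyaura coupling (trimethylboroxine, Pd(OAc)2, 2-dicyclohexylphosphino-2',6'-dimethoxybiphenyl, K3PO4, dioxane, 100 °C) to give 9. The aryne is thus exchanged for ortho-lithiation plus cross-coupling, at the cost of one step.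

**Step 8.**
- What may go wrong: the chelated, hindered ring B hydroxyl may alkylate slowly. The phenoxide, which is para-related to a good leaving aryloxide, may instead cause acyl migration or cleavage of the freshly made depside ester.
- Fallback: it sets out from 11 and returns at 19, so that ring B is differentiated before any depside bond exists. Chloromethyl methyl ether and ethyldiisopropylamine protect the 4-hydroxyl of 11 as 2-hydroxy-4-(methoxymethoxy)-6-methylbenzaldehyde F2. Benzylation with 14 and K2CO3 in DMF gives 2-(benzyloxy)-4-(methoxymethoxy)-6-methylbenzaldehyde F3. HCl in methanol frees 2-(benzyloxy)-4-hydroxy-6-methylbenzaldehyde F4, which is acylated with chloride 17 (from 16) and Et3N to give 19. This detour also removes the site-selectivity demand of step 7.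

**Step 10.**
- What may go wrong: the large, doubly ortho-substituted chloride 21 may acylate slowly. During a long reaction the phenoxide or the acyl-transfer catalyst may attack the existing B–C ester and scramble the depside links, or a benzyl ether may be lost during chlorination.
- Fallback: it sets out from 11 and 10 and returns at 23, forming the A–B bond while no other depside link is present.
  - Double benzylation of 11 with 14 gives 2,4-bis(benzyloxy)-6-methylbenzaldehyde F5.
  - Pinnick oxidation gives 2,4-bis(benzyloxy)-6-methylbenzoic acid F6.
  - Oxalyl chloride gives 2,4-bis(benzyloxy)-6-methylbenzoyl chloride F7, which acylates 10 to methyl 4-{[2,4-bis(benzyloxy)-6-methylbenzoyl]oxy}-2-methoxy-6-methylbenzoate F8.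
  - Hydrogenolysis gives methyl 4-[(2,4-dihydroxy-6-methylbenzoyl)oxy]-2-methoxy-6-methylbenzoate F9, the same compound as A9.
  - Chloride 17 acylates the para hydroxyl of F9 (the ortho one is hydrogen-bonded to the ester carbonyl) to give methyl 4-({4-{[2-(benzyloxy)-4-methoxy-6-methylbenzoyl]oxy}-2-hydroxy-6-methylbenzoyl}oxy)-2-methoxy-6-methylbenzoate F10.
  - A final hydrogenolysis gives 23.

## Further compounds

F1 | step 2 | methyl 2-chloro-6-methoxy-4-[(triisopropylsilyl)oxy]benzoate | COC(=O)c1c(Cl)cc(O[Si](C(C)C)(C(C)C)C(C)C)cc1OC
F2 | step 8 | 2-hydroxy-4-(methoxymethoxy)-6-methylbenzaldehyde | COCOc1cc(C)c(C=O)c(O)c1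
F3 | step 8 | 2-(benzyloxy)-4-(methoxymethoxy)-6-methylbenzaldehyde | COCOc1cc(C)c(C=O)c(OCc2ccccc2)c1
F4 | step 8 | 2-(benzyloxy)-4-hydroxy-6-methylbenzaldehyde | Cc1cc(O)cc(OCc2ccccc2)c1C=O
F5 | step 10 | 2,4-bis(benzyloxy)-6-methylbenzaldehyde | Cc1cc(OCc2ccccc2)cc(OCc3ccccc3)c1C=O
F6 | step 10 | 2,4-bis(benzyloxy)-6-methylbenzoic acid | Cc1cc(OCc2ccccc2)cc(OCc3ccccc3)c1C(=O)O
F7 | step 10 | 2,4-bis(benzyloxy)-6-methylbenzoyl chloride | Cc1cc(OCc2ccccc2)cc(OCc3ccccc3)c1C(=O)Cl
F8 | step 10 | methyl 4-{[2,4-bis(benzyloxy)-6-methylbenzoyl]oxy}-2-methoxy-6-methylbenzoate | COC(=O)c1c(C)cc(OC(=O)c2c(C)cc(OCc3ccccc3)cc2OCc4ccccc4)cc1OC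
F9 | step 10 | methyl 4-[(2,4-dihydroxy-6-methylbenzoyl)oxy]-2-methoxy-6-methylbenzoate | COC(=O)c1c(C)cc(OC(=O)c2c(C)cc(O)cc2O)cc1OC
F10 | step 10 | methyl 4-({4-{[2-(benzyloxy)-4-methoxy-6-methylbenzoyl]oxy}-2-hydroxy-6-methylbenzoyl}oxy)-2-methoxy-6-methylbenzoate | COC(=O)c1c(C)cc(OC(=O)c2c(C)cc(OC(=O)c3c(C)cc(OC)cc3OCc4ccccc4)cc2O)cc1OC
A1 | alternative 1 | methyl 4-({2-(benzyloxy)-4-{[(2E)-5-diazo-3-methyl-4-oxopent-2-enoyl]oxy}-6-methylbenzoyl}oxy)-2-methoxy-6-methylbenzoate | COC(=O)c1c(C)cc(OC(=O)c2c(C)cc(OC(=O)/C=C(\C)C(=O)C=[N+]=[N-])cc2OCc3ccccc3)cc1OC
A2 | alternative 1 | methoxyacetylene (methoxyethyne) | COC#C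
A3 | alternative 1 | methyl 4-({2-(benzyloxy)-4-[(2-hydroxy-4-methoxy-6-methylbenzoyl)oxy]-6-methylbenzoyl}oxy)-2-methoxy-6-methylbenzoate | COC(=O)c1c(C)cc(OC(=O)c2c(C)cc(OC(=O)c3c(C)cc(OC)cc3O)cc2OCc4ccccc4)cc1OC
A4 | alternative 2 | 4-hydroxy-6-methyl-2H-pyran-2-one | Cc1cc(O)cc(=O)o1
A5 | alternative 2 | 6-methyl-2-oxo-2H-pyran-4-yl 2-(benzyloxy)-4-{[2-(benzyloxy)-4-methoxy-6-methylbenzoyl]oxy}-6-methylbenzoate | Cc1cc(OC(=O)c2c(C)cc(OC(=O)c3c(C)cc(OC)cc3OCc4ccccc4)cc2OCc5ccccc5)cc(=O)o1
A6 | alternative 2 | methyl 3-methoxypropiolate | COC#CC(=O)OC
A7 | alternative 2 | methyl 4-({2-(benzyloxy)-4-{[2-(benzyloxy)-4-methoxy-6-methylbenzoyl]oxy}-6-methylbenzoyl}oxy)-2-methoxy-6-methylbenzoate | COC(=O)c1c(C)cc(OC(=O)c2c(C)cc(OC(=O)c3c(C)cc(OC)cc3OCc4ccccc4)cc2OCc5ccccc5)cc1OC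
A8 | alternative 3 | methyl 2-methoxy-6-methyl-4-[(3,5,7-trioxooctanoyl)oxy]benzoate | COC(=O)c1c(C)cc(OC(=O)CC(=O)CC(=O)CC(C)=O)cc1OC
A9 | alternative 3 | methyl 4-[(2,4-dihydroxy-6-methylbenzoyl)oxy]-2-methoxy-6-methylbenzoate | COC(=O)c1c(C)cc(OC(=O)c2c(C)cc(O)cc2O)cc1OC
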